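The pivotal operation forms C1–C9 and C4–C5 together; ring A is closed afterwards at C2–C3. The step exploits the trans-vicinal pair on ring B: C9 carries the C1/C2/C15 unit and C5 the C4(isopropyl)–C3 chain, beta and alpha to C6, so ring B is cyclopent-2-enone with C6 as carbonyl. Copper-catalysed asymmetric addition of isopropenylmagnesium bromide at C9 and capture of the magnesium enolate at C5 by (E)-3-methyl-1-nitrobut-1-ene give both bonds and the C9, C5 and C4 stereocentres in one flask. The precursors are three achiral pieces: the enone, the alkenyl Grignard reagent and the nitroalkene, whose nitromethyl group masks the C3 aldehyde.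

Key step: step 4

Remark: ring A is C1 (exocyclic C15H2), C2 (OH), C3 (angelate), C4 (isopropyl), C5, C9; ring B is C5, C6 (ethylidene C10–C11), C7 (acetate), C8, C9; β is the face of H-5 and α that of H-9; the Grignard reagent is assumed to be made in diethyl ether, because THF would erode the enantioselectivity of the copper catalysis.

Step 1
Reactants: 1 isobutyraldehyde; 2 nitromethane
Product: 3 3-methyl-1-nitrobutan-2-ol (racemic)
Conditions: NaOH (cat.), MeOH, 0 °C
Reagents that add atoms: none
Why: Base-catalysed Henry (nitroaldol) addition to an unhindered aldehyde; the carbinol centre is racemic and is destroyed in step 2.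

Step 2
Reactants: 3 3-methyl-1-nitrobutan-2-ol
Product: 5 (E)-3-methyl-1-nitrobut-1-ene, via mesylate 4 (not isolated)
Conditions: MsCl, Et3N (2.2 equiv), CH2Cl2, 0 °C
Reagents that add atoms: none
Why: Mesylation and E1cB elimination of the β-nitro mesylate (dehydration of a Henry adduct) should give the conjugated nitroalkene as its stable E isomer.

Step 3
Reactants: 6 2-bromopropene
Product: 7 isopropenylmagnesium bromide (ether solution)
Conditions: Mg turnings, Et2O, reflux
Reagents that add atoms: magnesium, [Mg]
Why: Grignard formation by insertion of magnesium into the vinylic C–Br bond gives the alkenyl reagent free of THF.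

Step 4
Reactants: 8 cyclopent-2-en-1-one; 7 isopropenylmagnesium bromide; 5 (E)-3-methyl-1-nitrobut-1-ene
Product: 11 (2R,3R)-2-[(2S)-3-methyl-1-nitrobutan-2-yl]-3-(prop-1-en-2-yl)cyclopentan-1-one, via magnesium enolate 9 (not isolated), via magnesium nitronate 10 (not isolated)
Conditions: CuBr·SMe2 (5 mol %), (R)-1-[(SP)-2-(diphenylphosphino)ferrocenyl]ethyldicyclohexylphosphine (6 mol %), t-BuOMe, −78 °C, slow addition of 7; then 5, DMPU, THF, −78 → −40 °C; aq NH4Cl
Reagents that add atoms: none
Why: Transmetalation of 7 to the chiral copper–diphosphine complex and 1,4-addition at C9 release the regiodefined magnesium enolate 9, which adds through C5 to the β-carbon (C4) of nitroalkene 5 to give nitronate 10, protonated on work-up; the closest known reaction type is the copper/ferrocenyl-diphosphine-catalysed conjugate addition of Grignard reagents to cyclic enones with in situ trapping of the enolate by a Michael acceptor. No ring is closed. C9 is set by the chiral ligand (the ligand enantiomer that gives 9R is kept), and C5 by approach of the nitroalkene anti to the new isopropenyl group, which is also the thermodynamically favoured trans arrangement next to the ketone. C4 is set by the way the nitroalkene faces the enolate: the isomer drawn needs the extended (antiperiplanar) arrangement with the isopropyl group turned away from ring B, whereas a magnesium-bridged synclinal arrangement would give the C4 epimer, so DMPU is added to take magnesium off the nitro group; this is the least secure element of the step. The step also needs 1,4- over 1,2-addition and capture of 9 by the nitroalkene faster than its attack on unreacted enone, which copper catalysis, slow addition of 7 at −78 °C and the high electrophilicity of 5 should secure. Any 4-epimer is expected to lag at the ring closure of step 6, where it would have to cyclise with an axial isopropyl group, and is separated there.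

Step 5
Reactants: 11 (2R,3R)-2-[(2S)-3-methyl-1-nitrobutan-2-yl]-3-(prop-1-en-2-yl)cyclopentan-1-one
Product: 13 (2S)-3-methyl-2-[(1R,5R)-2-oxo-5-(prop-1-en-2-yl)cyclopentyl]butanal, via sodium nitronate 12 (not isolated)
Conditions: NaOMe (1.05 equiv), MeOH, 0 °C; then TiCl3, NH4OAc buffer (pH 5–6), H2O–THF, rt
Reagents that add atoms: water, O
Why: Reductive (McMurry) Nef reaction: TiCl3 reduces the nitronate to the imine, which is hydrolysed in the buffered medium, so the isopropenyl group, the ketone and the epimerisable C4 and C5 centres should be left untouched.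

Step 6
Reactants: 13 (2S)-3-methyl-2-[(1R,5R)-2-oxo-5-(prop-1-en-2-yl)cyclopentyl]butanal
Product: 14 3β-hydroxy-4β-isopropyl-1(15)-methylene-trans-hydrindan-6-one (H-5β; H-9α)
Conditions: Me2AlCl (2.5 equiv), CH2Cl2, −78 → −20 °C
Reagents that add atoms: none
Why: Lewis-acid-promoted intramolecular carbonyl-ene reaction of the type-two (Snider) class, a six-membered closure in which C3 bonds to the methylene carbon of the isopropenyl group (C2) while a methyl hydrogen passes to oxygen and leaves the exocyclic C1=C15 bond; the chair transition state keeps C6, C8 and the isopropyl group equatorial and needs the carbonyl oxygen axial to reach that hydrogen, which sets the axial 3β-hydroxyl, and the aldehyde reacts in preference to the ketone.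

Step 7
Reactants: 14 3β-hydroxy-4β-isopropyl-1(15)-methylene-trans-hydrindan-6-one
Product: 15 3β-angeloyloxy-4β-isopropyl-1(15)-methylene-trans-hydrindan-6-one
Conditions: angelic acid, 2,4,6-trichlorobenzoyl chloride, Et3N, toluene, rt; then 14, 80 °C (no DMAP)
Reagents that add atoms: angelic acid, C/C=C(/C)C(=O)O
Why: Yamaguchi-type acylation through the mixed 2,4,6-trichlorobenzoic anhydride, run without DMAP, is the established way to esterify hindered secondary alcohols with angelic acid without isomerisation to the tiglate.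

Step 8
Reactants: 15 3β-angeloyloxy-4β-isopropyl-1(15)-methylene-trans-hydrindan-6-one
Product: 16 3β-angeloyloxy-2α-hydroxy-4β-isopropyl-1(15)-methylene-trans-hydrindan-6-one
Conditions: SeO2 (0.5 equiv), t-BuOOH, CH2Cl2, rt
Reagents that add atoms: tert-butyl hydroperoxide, CC(C)(C)OO (oxygen relayed by catalytic selenium dioxide, O=[Se]=O)
Why: SeO2 allylic hydroxylation (ene reaction at C15, then [2,3]-sigmatropic shift) of a 1,1-disubstituted exocyclic alkene prefers the ring CH2 (C2) over the ring-fusion CH (C9) and replaces the axial C2–H suprafacially, which should give the axial 2α-alcohol trans to the 3β-ester.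

Step 9
Reactants: 16 3β-angeloyloxy-2α-hydroxy-4β-isopropyl-1(15)-methylene-trans-hydrindan-6-one
Product: 17 3β-angeloyloxy-2α-(tert-butyldimethylsilyloxy)-4β-isopropyl-1(15)-methylene-trans-hydrindan-6-one
Conditions: TBSOTf, 2,6-lutidine, CH2Cl2, −78 °C
Reagents that add atoms: tert-butyldimethylsilyl triflate, CC(C)(C)[Si](C)(C)OS(=O)(=O)C(F)(F)F
Why: Silyl triflate silylation of the hindered axial allylic alcohol masks it for the ring B steps, and at −78 °C the ketone should not be enol-silylated.

Step 10
Reactants: 17 3β-angeloyloxy-2α-(tert-butyldimethylsilyloxy)-4β-isopropyl-1(15)-methylene-trans-hydrindan-6-one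
Product: 19 7-(triethylsilyloxy) derivative of 17 (C7 epimers), via triethylsilyl enol ether 18 (not isolated)
Conditions: KN(SiMe3)2, Et3SiCl, THF, −78 °C; then m-CPBA (1.0 equiv), NaHCO3, CH2Cl2, −20 °C
Reagents that add atoms: chlorotriethylsilane, CC[Si](Cl)(CC)CC; 3-chloroperbenzoic acid, OOC(=O)c1cccc(Cl)c1
Why: Kinetic deprotonation occurs at the accessible C7 methylene and not at the hindered ring-fusion C5–H, and Rubottom oxidation of the electron-rich silyl enol ether (much faster than epoxidation of the methylene or angelate double bonds, with silyl migration to the new oxygen) gives the 7-silyloxy ketone; C7 is left unassigned because it later passes through a ketone.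

Step 11
Reactants: 19 7-(triethylsilyloxy) derivative of 17
Product: 20 3β-angeloyloxy-2α-(tert-butyldimethylsilyloxy)-6(10)Z-ethylidene-4β-isopropyl-1(15)-methylene-7-(triethylsilyloxy)-trans-hydrindane (C7 epimers)
Conditions: EtPPh3Br, KN(SiMe3)2, THF, 0 °C; then 19, −78 °C → rt
Reagents that add atoms: ethyltriphenylphosphonium bromide, CC[P+](c1ccccc1)(c1ccccc1)c1ccccc1.[Br-]
Why: Wittig ethylidenation with a salt-free non-stabilised ylide, relying on the Z-selective olefination of α-alkoxy ketones, in which the ylide substituent ends up cis to the oxygenated α-carbon, so C11 should come out syn to C7 as in the target, reinforced by the bulky C7 siloxy group.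

Step 12
Reactants: 20 bis-silyl ether (C7 epimers)
Product: 21 3β-angeloyloxy-2α-(tert-butyldimethylsilyloxy)-6(10)Z-ethylidene-7-hydroxy-4β-isopropyl-1(15)-methylene-trans-hydrindane (C7 epimers)
Conditions: PPTS (cat.), MeOH–CH2Cl2, 0 °C
Reagents that add atoms: none
Why: Acid-catalysed methanolysis removes a triethylsilyl ether far faster than a tert-butyldimethylsilyl ether, so only the C7 hydroxyl should be set free.

Step 13
Reactants: 21 C7 allylic alcohol (C7 epimers)
Product: 22 3β-angeloyloxy-2α-(tert-butyldimethylsilyloxy)-6(10)Z-ethylidene-4β-isopropyl-1(15)-methylene-trans-hydrindan-7-one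
Conditions: Dess–Martin periodinane, NaHCO3, CH2Cl2, 0 °C → rt
Reagents that add atoms: none
Why: Dess–Martin oxidation under buffered, non-basic conditions converges both C7 epimers on the Z-enone without touching the silyl ether, the ester or the alkene geometry.

Step 14
Reactants: 22 Z-enone
Product: 23 3β-angeloyloxy-2α-(tert-butyldimethylsilyloxy)-6(10)Z-ethylidene-7β-hydroxy-4β-isopropyl-1(15)-methylene-trans-hydrindane (7S)
Conditions: (R)-2-methyl-CBS-oxazaborolidine (0.5 equiv), catecholborane, toluene, −78 °C
Reagents that add atoms: none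
Why: Corey–Bakshi–Shibata reduction under reagent control: the oxazaborolidine binds the carbonyl oxygen on the side of the small C8 methylene and delivers hydride to the face that gives the 7S (7β) allylic alcohol, with the alkylidene carbon C6 as the large group; catecholborane at −78 °C should leave the alkenes and the ester alone.

Step 15
Reactants: 23 7β-alcohol
Product: 24 7β-acetoxy-3β-angeloyloxy-2α-(tert-butyldimethylsilyloxy)-6(10)Z-ethylidene-4β-isopropyl-1(15)-methylene-trans-hydrindane
Conditions: Ac2O, pyridine, DMAP (cat.), CH2Cl2, 0 °C → rt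
Reagents that add atoms: acetic anhydride, CC(=O)OC(C)=O
Why: DMAP-catalysed acetylation of the only free hydroxyl; angelate esters are not isomerised under these conditions.

Step 16
Reactants: 24 7β-acetate silyl ether
Product: 25 CNP0113604.1 (7β-acetoxy-3β-angeloyloxy-2α-hydroxy-6(10)Z-ethylidene-4β-isopropyl-1(15)-methylene-trans-hydrindane)
Conditions: HF·pyridine, THF–pyridine, 0 °C → rt
Reagents that add atoms: none
Why: Fluoride cleavage of the silyl ether with buffered HF·pyridine should leave the acetate, the angelate and both alkenes intact and reveal the 2α-hydroxyl of the target.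

Compound list
1 | isobutyraldehyde | CC(C)C=O | starting material
2 | nitromethane | C[N+](=O)[O-] | starting material
3 | 3-methyl-1-nitrobutan-2-ol (racemic) | CC(C)C(O)C[N+](=O)[O-] | intermediate
4 | 3-methyl-1-nitrobutan-2-yl methanesulfonate (racemic, not isolated) | CC(C)C(OS(C)(=O)=O)C[N+](=O)[O-] | intermediate
5 | (E)-3-methyl-1-nitrobut-1-ene | CC(C)/C=C/[N+](=O)[O-] | intermediate
6 | 2-bromopropene | CC(Br)=C | starting material
7 | isopropenylmagnesium bromide | CC(=C)[Mg]Br | intermediate
8 | cyclopent-2-en-1-one | O=C1C=CCC1 | starting material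
9 | bromomagnesium (R)-3-(prop-1-en-2-yl)cyclopent-1-en-1-olate (not isolated) | Br[Mg]OC1=C[C@H](C(C)=C)CC1 | intermediate
10 | bromomagnesium nitronate of 11 (not isolated) | O=C1CC[C@@H](C(C)=C)[C@@H]1[C@H](C(C)C)C=[N+]([O-])O[Mg]Br | intermediate
11 | (2R,3R)-2-[(2S)-3-methyl-1-nitrobutan-2-yl]-3-(prop-1-en-2-yl)cyclopentan-1-one | O=C1CC[C@@H](C(C)=C)[C@@H]1[C@H](C(C)C)C[N+]([O-])=O | intermediate
12 | sodium nitronate of 11 (not isolated) | O=C1CC[C@@H](C(C)=C)[C@@H]1[C@H](C(C)C)C=[N+]([O-])[O-].[Na+] | intermediate
13 | (2S)-3-methyl-2-[(1R,5R)-2-oxo-5-(prop-1-en-2-yl)cyclopentyl]butanal | O=C1CC[C@@H](C(C)=C)[C@@H]1[C@H](C(C)C)C=O | intermediate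
14 | 3β-hydroxy-4β-isopropyl-1(15)-methylene-trans-hydrindan-6-one | C=C1C[C@@H](O)[C@@H](C(C)C)[C@@H]2C(=O)CC[C@@H]12 | intermediate
15 | 3β-angeloyloxy-4β-isopropyl-1(15)-methylene-trans-hydrindan-6-one | C=C1C[C@@H](OC(=O)/C(C)=C\C)[C@@H](C(C)C)[C@@H]2C(=O)CC[C@@H]12 | intermediate
16 | 3β-angeloyloxy-2α-hydroxy-4β-isopropyl-1(15)-methylene-trans-hydrindan-6-one | C=C1[C@H](O)[C@@H](OC(=O)/C(C)=C\C)[C@@H](C(C)C)[C@@H]2C(=O)CC[C@@H]12 | intermediate
17 | 2α-TBS ether of 16 | C=C1[C@H](O[Si](C)(C)C(C)(C)C)[C@@H](OC(=O)/C(C)=C\C)[C@@H](C(C)C)[C@@H]2C(=O)CC[C@@H]12 | intermediate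
18 | C6 triethylsilyl enol ether of 17, C6=C7 (not isolated) | C=C1[C@H](O[Si](C)(C)C(C)(C)C)[C@@H](OC(=O)/C(C)=C\C)[C@@H](C(C)C)[C@@H]2C(O[Si](CC)(CC)CC)=CC[C@@H]12 | intermediate
19 | 7-(triethylsilyloxy) derivative of 17 (C7 epimers) | C=C1[C@H](O[Si](C)(C)C(C)(C)C)[C@@H](OC(=O)/C(C)=C\C)[C@@H](C(C)C)[C@@H]2C(=O)C(O[Si](CC)(CC)CC)C[C@@H]12 | intermediate
20 | 6(10)Z-ethylidene 2α-TBS, 7-TES bis-silyl ether (C7 epimers) | C=C1[C@H](O[Si](C)(C)C(C)(C)C)[C@@H](OC(=O)/C(C)=C\C)[C@@H](C(C)C)[C@@H]2/C(=C/C)C(O[Si](CC)(CC)CC)C[C@@H]12 | intermediate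
21 | 6(10)Z-ethylidene 7-alcohol, 2α-TBS ether (C7 epimers) | C=C1[C@H](O[Si](C)(C)C(C)(C)C)[C@@H](OC(=O)/C(C)=C\C)[C@@H](C(C)C)[C@@H]2/C(=C/C)C(O)C[C@@H]12 | intermediate
22 | 6(10)Z-ethylidene 7-ketone, 2α-TBS ether | C=C1[C@H](O[Si](C)(C)C(C)(C)C)[C@@H](OC(=O)/C(C)=C\C)[C@@H](C(C)C)[C@@H]2/C(=C/C)C(=O)C[C@@H]12 | intermediate
23 | 7β-alcohol (7S), 2α-TBS ether | C=C1[C@H](O[Si](C)(C)C(C)(C)C)[C@@H](OC(=O)/C(C)=C\C)[C@@H](C(C)C)[C@@H]2/C(=C/C)[C@@H](O)C[C@@H]12 | intermediate
24 | 7β-acetate, 2α-TBS ether | C=C1[C@H](O[Si](C)(C)C(C)(C)C)[C@@H](OC(=O)/C(C)=C\C)[C@@H](C(C)C)[C@@H]2/C(=C/C)[C@@H](OC(C)=O)C[C@@H]12 | intermediate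
25 | CNP0113604.1 | C=C1[C@H](O)[C@@H](OC(=O)/C(C)=C\C)[C@@H](C(C)C)[C@@H]2/C(=C/C)[C@@H](OC(C)=O)C[C@@H]12 | target

Total step count: 16. Longest linear sequence: 15 steps (steps 1, 2 and 4–16).

Steps most likely to fail

Step 4. The nitroalkene may engage the magnesium enolate through a metal-bridged synclinal arrangement and so deliver mainly the C4 epimer. Alkenyl transfer to the five-membered enone may also proceed with low enantioselectivity, or the enolate may be consumed by unreacted enone. Fallback, setting out from 8, 7 and 1 and returning at 11: the same copper-catalysed addition of 7 to 8 is run, but enolate 9 is captured by isobutyraldehyde 1 (conjugate addition–aldol) to give the β-hydroxy ketone F1. Mesylation gives the mesylate F2, which DBU eliminates to the (E)-isobutylidene ketone F3. DBU-mediated conjugate addition of nitromethane 2 to F3, from the face opposite the pseudoaxial isopropenyl group on C9, then creates C4 with the required configuration under substrate control, and protonation at C5 trans to C9 gives 11.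

Step 8. The ene stage of the SeO2 oxidation may abstract the ring-fusion C9–H instead of the C2–H, which is deactivated by the neighbouring acyloxy group, or the allylic alcohol may be oxidised further. Fallback, setting out from 14 and returning at 17: the oxidation is run before acylation, so that SeO2/t-BuOOH acts on the free homoallylic alcohol and gives the trans-diaxial diol F4. The less hindered allylic C2 hydroxyl is silylated selectively (TBSOTf, 2,6-lutidine, −78 °C) to give the mono-silyl ether F5, and the remaining C3 hydroxyl is esterified with angelic acid as in step 7 to give 17.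

Step 11. The basic ylide may enolise the ketone toward C5 and epimerise the ring fusion, or the ethylidene may form with its methyl group on the C5 side. Fallback, setting out from 17 and returning at 21: the kinetic enolate of 17 is trapped with PhNTf2 as the enol triflate F6, and Stille coupling with Bu3SnCH=CH2 (Pd(PPh3)4, LiCl) gives the 1-vinylcyclopentene F7. Palladium-catalysed 1,4-hydrosilylation with HSiCl3 (PdCl2(PhCN)2, PPh3) puts hydrogen on C11 and silicon on C7 through the s-cis diene and gives the Z-configured allyltrichlorosilane F8. Ethanolysis (EtOH, Et3N) gives the triethoxysilane F9, and Tamao oxidation (H2O2, KF, KHCO3) gives the C7 alcohol 21.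

Further compounds
F1 | step 4 | (2R,3R)-2-(1-hydroxy-2-methylpropyl)-3-(prop-1-en-2-yl)cyclopentan-1-one (carbinol epimers) | O=C1CC[C@@H](C(C)=C)[C@@H]1C(O)C(C)C
F2 | step 4 | methanesulfonate of F1 | O=C1CC[C@@H](C(C)=C)[C@@H]1C(OS(C)(=O)=O)C(C)C
F3 | step 4 | (E)-2-(2-methylpropylidene)-3-(prop-1-en-2-yl)cyclopentan-1-one (C3 as in 11) | O=C1CC[C@@H](C(C)=C)/C1=C\C(C)C
F4 | step 8 | 2α,3β-dihydroxy-4β-isopropyl-1(15)-methylene-trans-hydrindan-6-one | C=C1[C@H](O)[C@@H](O)[C@@H](C(C)C)[C@@H]2C(=O)CC[C@@H]12
F5 | step 8 | 2α-(tert-butyldimethylsilyloxy)-3β-hydroxy-4β-isopropyl-1(15)-methylene-trans-hydrindan-6-one | C=C1[C@H](O[Si](C)(C)C(C)(C)C)[C@@H](O)[C@@H](C(C)C)[C@@H]2C(=O)CC[C@@H]12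
F6 | step 11 | C6 enol triflate of 17 (C6=C7) | C=C1[C@H](O[Si](C)(C)C(C)(C)C)[C@@H](OC(=O)/C(C)=C\C)[C@@H](C(C)C)[C@@H]2C(OS(=O)(=O)C(F)(F)F)=CC[C@@H]12
F7 | step 11 | 6-vinyl-6,7-ene (1-vinylcyclopentene) | C=C1[C@H](O[Si](C)(C)C(C)(C)C)[C@@H](OC(=O)/C(C)=C\C)[C@@H](C(C)C)[C@@H]2C(C=C)=CC[C@@H]12
F8 | step 11 | 6(10)Z-ethylidene-7-(trichlorosilyl) compound (C7 epimers) | C=C1[C@H](O[Si](C)(C)C(C)(C)C)[C@@H](OC(=O)/C(C)=C\C)[C@@H](C(C)C)[C@@H]2/C(=C/C)C([Si](Cl)(Cl)Cl)C[C@@H]12
F9 | step 11 | 6(10)Z-ethylidene-7-(triethoxysilyl) compound (C7 epimers) | C=C1[C@H](O[Si](C)(C)C(C)(C)C)[C@@H](OC(=O)/C(C)=C\C)[C@@H](C(C)C)[C@@H]2/C(=C/C)C([Si](OCC)(OCC)OCC)C[C@@H]12
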